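Readings and results are calculated for substances that don't exist, noise included.

- Don't try to read what is dissolved in this flask: no column shows it, so work from the two rates that can be read.

in all of them: solid substrate 0.050 M; gas phase 2.2 mM (held); catalyst 1.2 mM

| run | remark | time |
|---|---|---|
| epsilon | the very flask that is asked about, followed so far |  |
| flask |  | 12 min |

epsilon run (percent of the solid substrate charged)

| time / min | target / % | solid substrate / % |
|---|---|---|
| 0.417 | 0.1 | 93.6 |
| 0.667 | 0.4 | 90.1 |
| 1.33 | 1.0 | 82.1 |
| 2.50 | 3.2 | 71.3 |
| 5.00 | 6.5 | 55.8 |

(standard deviation of a reading: 0.5 percentage points)

- solid substrate is a solid; its amount is given per volume of the solution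
- at the start none of the gas phase is in solution
- at the start none of the solid substrate is in solution

- how much target there is at 12 min, in percent of the solid substrate charged
- concentration of dissolved gas in solution at 12 min, in percent of saturation

- Take the last interval of the run, from 2.50 min to 5.00 min. The solid substrate falls by 0.0620 min⁻¹ of the charge, and target rises by 0.0132 min⁻¹, slower.
- Divide them so that time drops out: the harvest ratio, gain in c(target) per loss in c(solid substrate), is 0.213. Treat it as a reading, since each of its readings scatters by 0.5 percentage points.
- Then follow one curve. Fit the solid's fall in that interval as first order, 0.0980 min⁻¹, which leaves 28.1% at 12 min.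
- Multiply the further loss by the ratio and add it to the last target reading: my reckoning gives 12.4%. No reading shows dissolved gas, so give it no reckoning.
- The forecast differs, higher: 16% of target and 80% of saturation, holding that target “forms almost linearly”.
- The flask gives 15.4% and 94.3%, so the forecast's gas stands 14 points low.

    target + catalyst ⇌ isomer of the product + catalyst, rate k1*[catalyst]*[target] forward; the back reaction follows from the equilibrium constant (K = 2.30, k = 14.2 L mol⁻¹ s⁻¹)
    gas phase ⇌ dissolved gas, rate k2*(csat - [dissolved gas]) (kL = 0.287 s⁻¹)
    solid substrate ⇌ starting material, rate k3*(cs3 - [starting material]) while solid is left; crystals form when [starting material] > cs3 (solubility = 22.0 mM, k = 0.00636 s⁻¹)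
    starting material + dissolved gas + catalyst → catalyst + target (k = 895 L² mol⁻² s⁻¹)

- From 6.00 min to 12.0 min this flask's ratio is 0.292, above the reading. The same recipe read at 30 min shows 0.579 after the asked time.
- Target's half-life by its forward step into isomer of the product, the way back not counted, is 0.68 min, short against 12 min. At 12.0 min this flask holds 15.4% target beside 32.5% starting material and 28.6% isomer of the product.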